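## Retrosynthetic overview

1. The target (16) ⇒ two molecules of suberosenone (15), joined by Michael addition of the C4 lithium enolate of one to the exocyclic enone of the other.
2. 15 ⇒ tricyclic C2 ketone 12 by Wittig methylenation, then allylic oxidation at C3, so the methylene/ketone regiochemistry is unambiguous.
3. Cyclopentenone ring of 11 ⇒ intramolecular aldol condensation of 1,4-keto aldehyde 10 (acetyl on C1, formyl on C8 of a bicyclo[3.2.1]octene).
4. Bicyclo[3.2.1]octane 6 ⇒ intramolecular aldol (key ring closure) of keto aldehyde 5, made by organocatalytic Michael addition of β-keto ester 3 to crotonaldehyde 4.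
5. Ring order: gem-dimethylcyclopentane (from 1) → six-membered ring of the bicyclo[3.2.1]octane → cyclopentenone → dimerisation.

Assumption: the given SMILES is definitive; the quadrane units are (1S,5R,6S,9S) and (1S,5S,6S,9S) on tricyclo[4.3.2.0^1,5]undecane numbering, and the CIP labels in the names below were derived from the SMILES.

## Route

**Step 1**
Reactants: 1, 3-methylcyclopent-2-en-1-one
Product: 2, 3,3-dimethylcyclopentan-1-one
Conditions: MeMgBr, CuBr·SMe2 (5 mol%), TMSCl, THF, −78 → 0 °C; then 1 M HCl
Reagents that add atoms: methylmagnesium bromide, C[Mg]Br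
Why: Cu-catalysed, TMSCl-accelerated conjugate addition of methyl to the β-methyl enone builds the gem-dimethyl carbon; no stereocentre is formed.

**Step 2**
Reactants: 2, 3,3-dimethylcyclopentan-1-one
Product: 3, methyl 4,4-dimethyl-2-oxocyclopentane-1-carboxylate (racemic, enolisable)
Conditions: NaH, (MeO)2CO, THF, reflux; AcOH quench
Reagents that add atoms: dimethyl carbonate, COC(=O)OC
Why: Reversible Claisen-type C-acylation ends at the α-CH2 remote from the neopentyl position and is driven by deprotonation of the β-keto ester.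

**Step 3**
Reactants: 3, methyl 4,4-dimethyl-2-oxocyclopentane-1-carboxylate; 4, (E)-but-2-enal
Product: 5, methyl (1S)-4,4-dimethyl-2-oxo-1-[(2S)-4-oxobutan-2-yl]cyclopentane-1-carboxylate
Conditions: (R)-2-[diphenyl(trimethylsilyloxy)methyl]pyrrolidine (10 mol%), PhCO2H (10 mol%), toluene, 0 °C → rt
Reagents that add atoms: none (4 is a reactant)
Why: Iminium-catalysed (Jørgensen–Hayashi type) Michael addition in which the (R)-catalyst blocks the Re face of C3 of the E-iminium, so the enol adds to the Si face and sets the (S) methyl carbon, while an open synclinal transition state with the iminium chain anti to CO2Me sets the (1S) quaternary centre.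

**Step 4**
Reactants: 5
Product: 6, methyl (1S,2S,5S)-4-hydroxy-2,6,6-trimethyl-8-oxobicyclo[3.2.1]octane-1-carboxylate (C4 epimers)
Conditions: DBU (20 mol%), CH2Cl2, 0 °C
Reagents that add atoms: none
Why: Intramolecular aldol addition of the C3 ketone enolate to the tethered aldehyde closes the six-membered ring; the bridge can only form cis, so C5 is dictated by C1 and the C2 methyl ends up syn to the C8 carbonyl, and the carbinol configuration is irrelevant because it is removed next.

**Step 5**
Reactants: 6
Product: 7, methyl (1S,2S,5R)-2,6,6-trimethyl-8-oxobicyclo[3.2.1]oct-3-ene-1-carboxylate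
Conditions: Burgess reagent, toluene, 70 °C
Reagents that add atoms: none
Why: Burgess syn-elimination under neutral conditions avoids retro-aldol, and because the bridgehead hydrogen cannot be lost (Bredt) only the C3=C4 alkene forms.

**Step 6**
Reactants: 7
Product: 8, methyl (1S,2S,5R)-8-(methoxymethylidene)-2,6,6-trimethylbicyclo[3.2.1]oct-3-ene-1-carboxylate (E/Z mixture)
Conditions: Ph3P(Cl)CH2OMe, KHMDS, THF, 0 → 45 °C
Reagents that add atoms: (methoxymethyl)triphenylphosphonium chloride, [Cl-].COC[P+](c1ccccc1)(c1ccccc1)c1ccccc1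
Why: Wittig methoxymethylenation of the strained, non-enolisable bridging ketone adds the future C4 carbon and leaves the hindered quaternary ester untouched.

**Step 7**
Reactants: 8
Product: 9, 1-[(1S,2S,5R)-8-(methoxymethylidene)-2,6,6-trimethylbicyclo[3.2.1]oct-3-en-1-yl]ethan-1-one
Conditions: Me3SiCH2Li (2.5 equiv), THF/pentane, 0 °C → rt; then MeOH, rt
Reagents that add atoms: (trimethylsilyl)methyllithium, [Li]C[Si](C)(C)C (supplies the CH3 carbon)
Why: Acyl substitution gives an α-silyl ketone that is immediately enolised, which prevents over-addition; methanolysis of the C–Si bond then gives the methyl ketone, and the enol ether and alkene are inert.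

**Step 8**
Reactants: 9
Product: 10, (1S,2S,5S,8S)-1-acetyl-2,6,6-trimethylbicyclo[3.2.1]oct-3-ene-8-carbaldehyde (C8 epimers interconvert)
Conditions: 1 M HCl, THF, rt
Reagents that add atoms: water, O
Why: Acid hydrolysis of the enol ether unmasks the aldehyde; C8 is epimerisable and prefers CHO on the side of the gem-dimethyl two-carbon bridge, avoiding a syn-diaxial clash with the axial C2 methyl.

**Step 9**
Reactants: 10
Product: 11, (1S,5S,6S,9S)-9,11,11-trimethyltricyclo[4.3.2.0^1,5]undeca-3,7-dien-2-one
Conditions: NaOMe, MeOH, 50 °C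
Reagents that add atoms: none
Why: Intramolecular aldol condensation of the 1,4-keto aldehyde (methyl ketone enolate onto CHO) gives the cyclopentenone; C5 equilibrates through the aldehyde enol and the extended enolate, so the ring closes on the less congested two-carbon-bridge side and fixes (5S).

**Step 10**
Reactants: 11
Product: 12, (1S,5S,6S,9S)-9,11,11-trimethyltricyclo[4.3.2.0^1,5]undecan-2-one
Conditions: H2 (1 atm), 10% Pd/C, EtOAc, rt
Reagents that add atoms: none (H2 only)
Why: Heterogeneous hydrogenation saturates the enone C=C and the ring alkene; no new stereocentre is created and the ketone survives.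

**Step 11**
Reactants: 12
Product: 13, (1S,5S,6S,9S)-9,11,11-trimethyl-2-methylidenetricyclo[4.3.2.0^1,5]undecane
Conditions: Ph3PCH3Br, KOt-Bu, toluene, 90 °C
Reagents that add atoms: methyltriphenylphosphonium bromide, [Br-].C[P+](c1ccccc1)(c1ccccc1)c1ccccc1
Why: Wittig methylenation of the hindered cyclopentanone places the exocyclic methylene next to the quaternary carbon; no epimerisable stereocentre is adjacent.

**Step 12**
Reactants: 13
Product: 14, (1S,3RS,5S,6S,9S)-9,11,11-trimethyl-2-methylidenetricyclo[4.3.2.0^1,5]undecan-3-ol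
Conditions: SeO2 (0.5 equiv), t-BuOOH (3 equiv), CH2Cl2, rt
Reagents that add atoms: selenium dioxide, O=[Se]=O; tert-butyl hydroperoxide, CC(C)(C)OO (oxygen source)
Why: Sharpless SeO2 allylic oxidation (ene reaction then [2,3]-shift) can only oxidise C3, the sole allylic C–H position, and returns the double bond to the exocyclic position; the carbinol configuration is irrelevant.

**Step 13**
Reactants: 14
Product: 15, suberosenone, (1S,5S,6S,9S)-9,11,11-trimethyl-2-methylidenetricyclo[4.3.2.0^1,5]undecan-3-one
Conditions: Dess–Martin periodinane, NaHCO3, CH2Cl2, 0 °C → rt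
Reagents that add atoms: none
Why: Mild, buffered oxidation of the allylic alcohol gives the α-methylene ketone without conjugate-addition side reactions.

**Step 14**
Reactants: 15 (two molecules)
Product: 16, (1S,4R,5R,6S,9S)-9,11,11-trimethyl-2-methylidene-4-{[(1S,2S,5S,6S,9S)-9,11,11-trimethyl-3-oxotricyclo[4.3.2.0^1,5]undecan-2-yl]methyl}tricyclo[4.3.2.0^1,5]undecan-3-one
Conditions: LiHMDS (1.0 equiv), 15 (1.0 equiv), THF, −78 °C; then 15 (1.0 equiv), −78 → −40 °C; AcOH, −78 °C
Reagents that add atoms: none
Why: Intermolecular Michael addition in which C4 is the only enolisable position of 15; the enolate attacks the exocyclic enone on its face away from the gem-dimethyl bridge (cis to H-5, giving 4R), and kinetic protonation of the resulting hindered enolate anti to the axial C9′ methyl gives 2′S. A second Michael would create vicinal quaternary centres and is slow at −78 °C.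

## Compound list

1 | 3-methylcyclopent-2-en-1-one | CC1=CC(=O)CC1 | starting material
2 | 3,3-dimethylcyclopentan-1-one | CC1(C)CCC(=O)C1 | intermediate
3 | methyl 4,4-dimethyl-2-oxocyclopentane-1-carboxylate | COC(=O)C1CC(C)(C)CC1=O | intermediate
4 | (E)-but-2-enal (crotonaldehyde) | C/C=C/C=O | starting material
5 | methyl (1S)-4,4-dimethyl-2-oxo-1-[(2S)-4-oxobutan-2-yl]cyclopentane-1-carboxylate | O=CC[C@H](C)[C@@]1(C(=O)OC)CC(C)(C)CC1=O | intermediate
6 | methyl (1S,2S,5S)-4-hydroxy-2,6,6-trimethyl-8-oxobicyclo[3.2.1]octane-1-carboxylate (C4 epimers) | O=C1[C@@H]2C(O)C[C@H](C)[C@@]1(C(=O)OC)CC2(C)C | intermediate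
7 | methyl (1S,2S,5R)-2,6,6-trimethyl-8-oxobicyclo[3.2.1]oct-3-ene-1-carboxylate | O=C1[C@@H]2C=C[C@H](C)[C@@]1(C(=O)OC)CC2(C)C | intermediate
8 | methyl (1S,2S,5R)-8-(methoxymethylidene)-2,6,6-trimethylbicyclo[3.2.1]oct-3-ene-1-carboxylate (E/Z) | COC=C1[C@@H]2C=C[C@H](C)[C@@]1(C(=O)OC)CC2(C)C | intermediate
9 | 1-[(1S,2S,5R)-8-(methoxymethylidene)-2,6,6-trimethylbicyclo[3.2.1]oct-3-en-1-yl]ethan-1-one | COC=C1[C@@H]2C=C[C@H](C)[C@@]1(C(C)=O)CC2(C)C | intermediate
10 | (1S,2S,5S,8S)-1-acetyl-2,6,6-trimethylbicyclo[3.2.1]oct-3-ene-8-carbaldehyde | O=C[C@H]1[C@@H]2C=C[C@H](C)[C@@]1(C(C)=O)CC2(C)C | intermediate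
11 | (1S,5S,6S,9S)-9,11,11-trimethyltricyclo[4.3.2.0^1,5]undeca-3,7-dien-2-one | O=C1C=C[C@H]2[C@@H]3C=C[C@H](C)[C@]12CC3(C)C | intermediate
12 | (1S,5S,6S,9S)-9,11,11-trimethyltricyclo[4.3.2.0^1,5]undecan-2-one | O=C1CC[C@H]2[C@@H]3CC[C@H](C)[C@]12CC3(C)C | intermediate
13 | (1S,5S,6S,9S)-9,11,11-trimethyl-2-methylidenetricyclo[4.3.2.0^1,5]undecane | C=C1CC[C@H]2[C@@H]3CC[C@H](C)[C@]12CC3(C)C | intermediate
14 | (1S,3RS,5S,6S,9S)-9,11,11-trimethyl-2-methylidenetricyclo[4.3.2.0^1,5]undecan-3-ol | C=C1C(O)C[C@H]2[C@@H]3CC[C@H](C)[C@]12CC3(C)C | intermediate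
15 | suberosenone, (1S,5S,6S,9S)-9,11,11-trimethyl-2-methylidenetricyclo[4.3.2.0^1,5]undecan-3-one | C=C1C(=O)C[C@H]2[C@@H]3CC[C@H](C)[C@]12CC3(C)C | intermediate
16 | (1S,4R,5R,6S,9S)-9,11,11-trimethyl-2-methylidene-4-{[(1S,2S,5S,6S,9S)-9,11,11-trimethyl-3-oxotricyclo[4.3.2.0^1,5]undecan-2-yl]methyl}tricyclo[4.3.2.0^1,5]undecan-3-one | C=C1C(=O)[C@H](C[C@@H]2C(=O)C[C@H]3[C@@H]4CC[C@H](C)[C@]23CC4(C)C)[C@H]2[C@@H]3CC[C@H](C)[C@]12CC3(C)C | target

## Step count

Total step count: 14.
Longest linear sequence: 14 (1 → 15 in 13 steps, then the final step unites two molecules of 15).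

## Steps most likely to fail, with fallbacks

1. **Step 3** (diastereoselectivity at the quaternary carbon relative to the methyl centre, and ee). Fallback: add 3 to acrolein with a cinchona-alkaloid catalyst so only C1 is set, close the bicycle by the same aldol, oxidise C4–OH and dehydrogenate to the bicyclic enone, introduce the methyl by Me2CuLi addition from the face syn to C8, then remove the C4 oxygen via its enol triflate.

2. **Step 9** (ring closure and the C8/C5 configuration, which relies on thermodynamic control). Fallback: reverse the annulation polarity by converting the ester into an acetonyl group, aldol-condensing it onto the C8 ketone, and setting the ring-fusion hydrogen by Li/NH3 reduction of that enone (protonation of the β-carbanion) or by hydroxyl-directed hydrogenation from a retained C–OH on the three-carbon bridge.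

3. **Step 14** (oligomerisation, or the wrong C2′ epimer on protonation). Fallback: a crossed Mukaiyama–Michael reaction of the TBS dienol ether of 15 with 15 under Lewis acid catalysis, followed by low-temperature protodesilylation; or mask the donor enone as its PhSH adduct, couple, and regenerate the methylene by sulfoxide elimination.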